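The target is a β-aryl ketone: C8 of the flavonol A ring is bonded to the stereocentre that lies β to the heptanone carbonyl. This 1,3-relationship, and the phloroglucinol-type nucleophilicity of C8 (ortho to the 7-OH, para to the 5-OH), are exploited in a biomimetic, catalyst-controlled Friedel–Crafts conjugate addition of unprotected galangin to the diarylheptenone (E)-7-(4-hydroxy-3-methoxyphenyl)-1-phenylhept-4-en-3-one. In one operation a chiral primary-amine (iminium) catalyst joins the two natural-product halves, forms the C8–C bond and sets the only stereocentre (R), with no protecting group. The enone is made in two steps from coniferaldehyde.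

Key step: step 3

Remark on the chemistry: the facial sense of the cinchona primary amine is assumed from the usual shielding model for (E)-enone iminium ions. The quinine-derived amine is written; its commercial pseudo-enantiomer from quinidine would be used if the sense proves opposite for this substrate.

Step 1
Reactants: 1 coniferaldehyde, (E)-3-(4-hydroxy-3-methoxyphenyl)prop-2-enal
Product: 2 3-(4-hydroxy-3-methoxyphenyl)propanal
Conditions: H2 (1 atm), 5% Pd/C, Ph2S (cat.), EtOAc, rt
Reagents that add atoms: none
Why: Chemoselective heterogeneous hydrogenation of the conjugated C=C of a cinnamaldehyde; sulfide-poisoned Pd/C should leave the aldehyde and the arene untouched, and no stereocentre is formed.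

Step 2
Reactants: 2 3-(4-hydroxy-3-methoxyphenyl)propanal; 3 dimethyl (2-oxo-4-phenylbutyl)phosphonate
Product: 4 (E)-7-(4-hydroxy-3-methoxyphenyl)-1-phenylhept-4-en-3-one
Conditions: 3 (1.1 equiv), LiCl, i-Pr2NEt, MeCN, rt
Reagents that add atoms: none
Why: Horner–Wadsworth–Emmons olefination under Masamune–Roush conditions; the lithium-chelated β-ketophosphonate is deprotonated by the amine base, which is mild enough to spare the enolisable aldehyde and the free phenol, and the stabilised phosphonate should give the (E)-enone.

Step 3
Reactants: 4 (E)-7-(4-hydroxy-3-methoxyphenyl)-1-phenylhept-4-en-3-one; 5 galangin, 3,5,7-trihydroxy-2-phenyl-4H-chromen-4-one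
Product: 7 3,5,7-trihydroxy-8-[(3R)-1-(4-hydroxy-3-methoxyphenyl)-5-oxo-7-phenylheptan-3-yl]-2-phenyl-4H-chromen-4-one, via iminium ion 6 (not isolated)
Conditions: 4 (1.0 equiv), 5 (1.5 equiv), 9-amino-9-deoxy-epi-quinine (20 mol %), PhCO2H (40 mol %), THF, 30 °C, N2
Reagents that add atoms: none
Why: The primary amine condenses with the ketone of 4 to give the α,β-unsaturated iminium ion 6, while the quinuclidine nitrogen of the same catalyst hydrogen-bonds to the acidic 7-OH of 5 (a vinylogous acid), so that C8 of ring A adds to C5 of the heptenone; rearomatisation of ring A and hydrolysis of the resulting enamine release 7 and the catalyst. The closest known reaction type is the iminium-catalysed enantioselective Friedel–Crafts (Michael) addition of naphthols, other electron-rich phenols and the vinylogous acid 4-hydroxycoumarin to enones with 9-amino-9-deoxy-epi-cinchona amines, and the step copies the presumed conjugate addition by which flavonoid and diarylheptanoid are joined in the plant. No ring is closed. The single new stereocentre is set by the catalyst: in the s-trans (E)-iminium ion the quinoline and quinuclidine units should cover one face of C5, so that the hydrogen-bonded nucleophile is delivered to the Re face, which corresponds to (R). The step needs C8 over C6 attack, C- over O-alkylation and mono-alkylation: C8 carries only one exocyclic ortho substituent (C6 lies between two hydroxyl groups) and is the site at which 5,7-dihydroxyflavonols react with iminium electrophiles in Mannich aminomethylation, O-adducts revert by retro-oxa-Michael reaction, and the excess of 5 together with the bulk of the first side chain should suppress a second alkylation.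

Compound list
1 | coniferaldehyde, (E)-3-(4-hydroxy-3-methoxyphenyl)prop-2-enal | COc1cc(/C=C/C=O)ccc1O | starting material
2 | 3-(4-hydroxy-3-methoxyphenyl)propanal | COc1cc(CCC=O)ccc1O | intermediate
3 | dimethyl (2-oxo-4-phenylbutyl)phosphonate | COP(=O)(OC)CC(=O)CCc1ccccc1 | starting material
4 | (E)-7-(4-hydroxy-3-methoxyphenyl)-1-phenylhept-4-en-3-one | COc1cc(CC/C=C/C(=O)CCc2ccccc2)ccc1O | intermediate
5 | galangin, 3,5,7-trihydroxy-2-phenyl-4H-chromen-4-one | O=c1c(O)c(-c2ccccc2)oc2cc(O)cc(O)c12 | starting material
6 | iminium ion (cation) formed from the ketone of 4 and the primary amine of (8S,9S)-9-amino-9-deoxy-epi-quinine | COc1cc(CC/C=C/C(CCc2ccccc2)=[NH+][C@@H](c2ccnc3ccc(OC)cc23)[C@@H]2C[C@@H]3CCN2C[C@@H]3C=C)ccc1O | intermediate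
7 | 3,5,7-trihydroxy-8-[(3R)-1-(4-hydroxy-3-methoxyphenyl)-5-oxo-7-phenylheptan-3-yl]-2-phenyl-4H-chromen-4-one | COc1cc(CC[C@H](CC(=O)CCc2ccccc2)c2c(O)cc(O)c3c(=O)c(O)c(-c4ccccc4)oc23)ccc1O | target

Total step count: 3. Longest linear sequence: 3 steps (1 → 2 → 4 → 7).

Steps most likely to fail

Step 3. Three processes threaten it:
- regiochemical leakage to C6 and a second alkylation of ring A;
- poor facial selectivity, because the iminium ion of a non-methyl ketone can form as E/Z mixtures about C=N;
- slow iminium formation, or acid-promoted cyclodehydration of the product through its 7-OH.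

The fallback sets out from 5, uses 4 and comes back at 7. It makes the same bond regiospecifically with palladium and sets the stereocentre afterwards by asymmetric conjugate reduction. Galangin 5 is perbenzylated (BnBr, K2CO3, DMF, 70 °C) to 3,5,7-tris(benzyloxy)-2-phenyl-4H-chromen-4-one F1. Iodination (NIS, cat. TFA, CH2Cl2) should occur at C8, because the 5-O-benzyl group is turned toward C6 by the peri carbonyl and shields it, giving 3,5,7-tris(benzyloxy)-8-iodo-2-phenyl-4H-chromen-4-one F2. Heck coupling of F2 with enone 4 under ligand-free phase-transfer conditions (Pd(OAc)2, Bu4NCl, NaHCO3, DMF, 90 °C) should give 3,5,7-tris(benzyloxy)-8-[(3E)-1-(4-hydroxy-3-methoxyphenyl)-5-oxo-7-phenylhept-3-en-3-yl]-2-phenyl-4H-chromen-4-one F3. Copper hydride-catalysed asymmetric 1,4-reduction (Cu(OAc)2, the DTBM-SEGPHOS enantiomer that delivers hydride to the face leading to (R), excess (EtO)2MeSiH, t-BuOH, toluene, then fluoride work-up) should give 3,5,7-tris(benzyloxy)-8-[(3R)-1-(4-hydroxy-3-methoxyphenyl)-5-oxo-7-phenylheptan-3-yl]-2-phenyl-4H-chromen-4-one F4. Hydrogenolysis of the three benzyl ethers (H2, Pd/C, EtOAc/MeOH) returns to 7.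

Step 1. Over-reduction of the aldehyde, or incomplete reduction of the alkene, would give mixtures that are hard to separate. The fallback sets out from 1 and comes back at 2. It reduces exhaustively and then re-oxidises: H2, Pd/C, MeOH followed by NaBH4 in the same pot should give 3-(4-hydroxy-3-methoxyphenyl)propan-1-ol F5 as a single compound. Parikh–Doering oxidation of the primary alcohol (SO3·pyridine, DMSO, i-Pr2NEt, CH2Cl2, 0 °C), which should leave the phenol alone, returns to 2.

Step 2. Base-mediated self-aldolisation of the enolisable aldehyde, or stalling through phenoxide formation, would lower conversion. The fallback sets out from 2 and comes back at 4. It replaces the olefination by an enamine-mediated cross-aldol condensation with commercial 4-phenylbutan-2-one (pyrrolidine, AcOH, THF, rt). The terminal enamine of the methyl ketone should add to 2 to give 5-hydroxy-7-(4-hydroxy-3-methoxyphenyl)-1-phenylheptan-3-one F6, which is dehydrated on warming with catalytic TsOH in toluene to the (E)-enone 4.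

Further compounds
F1 | step 3 | 3,5,7-tris(benzyloxy)-2-phenyl-4H-chromen-4-one | O=c1c(OCc2ccccc2)c(-c2ccccc2)oc2cc(OCc3ccccc3)cc(OCc3ccccc3)c12
F2 | step 3 | 3,5,7-tris(benzyloxy)-8-iodo-2-phenyl-4H-chromen-4-one | O=c1c(OCc2ccccc2)c(-c2ccccc2)oc2c(I)c(OCc3ccccc3)cc(OCc3ccccc3)c12
F3 | step 3 | 3,5,7-tris(benzyloxy)-8-[(3E)-1-(4-hydroxy-3-methoxyphenyl)-5-oxo-7-phenylhept-3-en-3-yl]-2-phenyl-4H-chromen-4-one | COc1cc(CC/C(=C\C(=O)CCc2ccccc2)c2c(OCc3ccccc3)cc(OCc3ccccc3)c3c(=O)c(OCc4ccccc4)c(-c4ccccc4)oc23)ccc1O
F4 | step 3 | 3,5,7-tris(benzyloxy)-8-[(3R)-1-(4-hydroxy-3-methoxyphenyl)-5-oxo-7-phenylheptan-3-yl]-2-phenyl-4H-chromen-4-one | COc1cc(CC[C@H](CC(=O)CCc2ccccc2)c2c(OCc3ccccc3)cc(OCc3ccccc3)c3c(=O)c(OCc4ccccc4)c(-c4ccccc4)oc23)ccc1O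
F5 | step 1 | 3-(4-hydroxy-3-methoxyphenyl)propan-1-ol | COc1cc(CCCO)ccc1O
F6 | step 2 | 5-hydroxy-7-(4-hydroxy-3-methoxyphenyl)-1-phenylheptan-3-one (racemic) | COc1cc(CCC(O)CC(=O)CCc2ccccc2)ccc1O
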